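**Retrosynthetic overview**
- The strategy rests on ring A of the 4'-methoxyflavone half (unit 1; C4a, C5, C6, C7, C8, C8a). It shares C4a–C8a with pyranone ring C, has OH on C5 and C7 and carries the flavon-8-yl group of unit 2 on C8. This is the pattern left by a 1,3-dioxygenated four-carbon diene laid across a pyranone C=C bond.
- Last disconnection: the three phenols of unit 2 travel as benzyl ethers, so the single 4'-methyl ether distinguishes the two halves from the outset.
- Key disconnection: C8–C8a and C4a–C5 of ring A. This leads to a flavonyl-substituted 1-methoxy-1,3-bis(silyloxy)butadiene and 2-(4-methoxyphenyl)-5-(p-tolylsulfinyl)-4-pyranone, and the crowded 8,8'' bond is traced back to an ordinary aryl–CH2 bond.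
- Diene: apigenin → benzyl ethers → C8 iodide → arylacetate → Meldrum's acid homologation → double O-silylation. Pyranone: 4-ethynylanisole → ynoate → β-keto sulfoxide → enaminone → 6-endo oxa-Michael closure.
- Order of ring formation: ring C of unit 1, then ring A of unit 1. Ring B and all rings of unit 2 come with the starting materials.

Key step: step 12

Assumption: the target SMILES contains no stereocentre and defines no configuration for the 8,8'' axis, so the route aims at the racemic atropisomer.

**Step 1**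
Reactants: 1 apigenin
Product: 2 5,7-bis(benzyloxy)-2-[4-(benzyloxy)phenyl]-4H-chromen-4-one (tri-O-benzylapigenin)
Conditions: BnBr (4.5 equiv), K2CO3 (6 equiv), DMF, 80 °C
Reagents that add atoms: benzyl bromide, BrCc1ccccc1
Why: Williamson etherification of all three phenols; excess halide and heat are needed only for the 5-OH, which is hydrogen-bonded to the C4 carbonyl.

**Step 2**
Reactants: 2 tri-O-benzylapigenin
Product: 3 5,7-bis(benzyloxy)-2-[4-(benzyloxy)phenyl]-8-iodo-4H-chromen-4-one
Conditions: I2 (1.1 equiv), CF3CO2Ag (1.1 equiv), CH2Cl2, 0 °C → rt, dark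
Reagents that add atoms: iodine, II
Why: Electrophilic aromatic iodination by CF3CO2I generated in situ attacks ring A, the most electron-rich ring, and in fully etherified 5,7-dioxygenated flavones goes to C8 rather than C6, which is shielded by two flanking benzyloxy groups.

**Step 3**
Reactants: 3 8-iodo-tri-O-benzylapigenin
Product: 4 ethyl 2-{5,7-bis(benzyloxy)-2-[4-(benzyloxy)phenyl]-4-oxo-4H-chromen-8-yl}acetate
Conditions: BrZnCH2CO2Et (2.5 equiv, 0.5 M in THF), Pd(dba)2 (5 mol %), XPhos (10 mol %), THF, 60 °C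
Reagents that add atoms: (2-ethoxy-2-oxoethyl)zinc bromide, CCOC(=O)C[Zn]Br
Why: Negishi-type cross-coupling of a Reformatsky reagent (palladium-catalysed ester α-arylation): zerovalent palladium bearing the bulky biarylphosphine inserts into the di-ortho-oxygenated carbon–iodine bond, and the weakly basic zinc enolate leaves the flavone carbonyl and the benzyl ethers untouched.

**Step 4**
Reactants: 4 ethyl flavon-8-ylacetate
Product: 5 2-{5,7-bis(benzyloxy)-2-[4-(benzyloxy)phenyl]-4-oxo-4H-chromen-8-yl}acetic acid
Conditions: LiOH·H2O (3 equiv), THF–MeOH–H2O, rt; 1 M HCl to pH 3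
Reagents that add atoms: lithium hydroxide, [Li+].[OH-]
Why: Saponification of an unhindered ethyl ester at room temperature is much faster than hydroxide attack at C2 of the flavone, and benzyl ethers are inert to base.

**Step 5**
Reactants: 5 flavon-8-ylacetic acid; 6 Meldrum's acid
Product: 8 methyl 4-{5,7-bis(benzyloxy)-2-[4-(benzyloxy)phenyl]-4-oxo-4H-chromen-8-yl}-3-oxobutanoate, via acyl Meldrum's acid 7 (not isolated)
Conditions: 6 (1.1 equiv), DCC (1.1 equiv), DMAP (1.5 equiv), CH2Cl2, 0 °C → rt; filter, wash (aq KHSO4), concentrate; MeOH–toluene (1:1), reflux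
Reagents that add atoms: methanol, CO
Why: Meldrum's acid β-keto ester synthesis: carbodiimide/DMAP C-acylation gives 7, which undergoes methanolysis and decarboxylation (loss of acetone and CO2) on heating, conditions that touch neither the flavone nor the benzyl ethers.

**Step 6**
Reactants: 8 β-keto ester
Product: 9 methyl (E)-4-{5,7-bis(benzyloxy)-2-[4-(benzyloxy)phenyl]-4-oxo-4H-chromen-8-yl}-3-(trimethylsilyloxy)but-2-enoate (E drawn; any Z isomer is carried along)
Conditions: TMSCl (1.8 equiv), Et3N (2.0 equiv), toluene–CH2Cl2, rt, 48 h; filter under argon, concentrate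
Reagents that add atoms: chlorotrimethylsilane, C[Si](C)(C)Cl
Why: O-Silylation of the enol form of the β-keto ester by TMSCl/Et3N is the first stage of the standard two-stage preparation of 1,3-bis(silyloxy)dienes, and the E/Z ratio is irrelevant because this double bond becomes the central single bond of the diene.

**Step 7**
Reactants: 9 mono(silyl enol ether)
Product: 11 5,7-bis(benzyloxy)-2-[4-(benzyloxy)phenyl]-8-[(1Z,3Z)-4-methoxy-2,4-bis(trimethylsilyloxy)buta-1,3-dien-1-yl]-4H-chromen-4-one, via lithium dienolate 10 (not isolated)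
Conditions: LiHMDS (1.1 equiv), THF, −78 °C, 1 h; TMSCl (1.3 equiv), −78 → 0 °C; concentrate, extract into dry toluene, filter under argon; used at once
Reagents that add atoms: chlorotrimethylsilane, C[Si](C)(C)Cl
Why: Vinylogous (γ) deprotonation at the benzylic CH2, by far the most acidic site, and O-silylation of dienolate 10 complete the Chan-type diene; allylic strain puts the bulky aryl group cis to the silyloxy group (1Z), the outward position in the s-cis diene, and LiHMDS is too weak a base to metalate the flavone C3–H (the ketene-acetal geometry is of no consequence).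

**Step 8**
Reactants: 12 4-ethynylanisole
Product: 14 methyl 3-(4-methoxyphenyl)prop-2-ynoate, via lithium acetylide 13 (not isolated)
Conditions: n-BuLi (1.05 equiv), THF, −78 °C; ClCO2Me (1.3 equiv), −78 °C → rt
Reagents that add atoms: methyl chloroformate, COC(=O)Cl
Why: Deprotonation of the terminal alkyne and C-acylation of acetylide 13 by the chloroformate is a standard ynoate synthesis.

**Step 9**
Reactants: 15 methyl p-tolyl sulfoxide (racemic); 14 methyl 3-(4-methoxyphenyl)prop-2-ynoate
Product: 17 4-(4-methoxyphenyl)-1-[(4-methylphenyl)sulfinyl]but-3-yn-2-one (racemic at sulfur), via lithiated sulfoxide 16 (not isolated)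
Conditions: 15 (2.1 equiv), LDA (2.1 equiv), THF, −78 °C, 30 min; 14 (1.0 equiv), −78 °C, 1 h; sat. aq NH4Cl
Reagents that add atoms: none
Why: Claisen-type acylation of an α-sulfinyl carbanion by an ester (standard β-keto sulfoxide synthesis): the hard lithium carbanion attacks the ester carbonyl at −78 °C in preference to the aryl-capped alkyne, and the second equivalent deprotonates 17 as it forms, which prevents further addition.

**Step 10**
Reactants: 17 alkynyl β-keto sulfoxide
Product: 18 (1Z)-1-(dimethylamino)-5-(4-methoxyphenyl)-2-[(4-methylphenyl)sulfinyl]pent-1-en-4-yn-3-one (push–pull alkene, geometry labile and without consequence)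
Conditions: Me2NCH(OMe)2 (1.5 equiv), toluene, rt → 40 °C; concentrate
Reagents that add atoms: N,N-dimethylformamide dimethyl acetal, COC(OC)N(C)C
Why: Condensation of an amide acetal with the only acidic methylene, flanked by ketone and sulfinyl group, gives the enaminone and brings in the carbon that becomes C6 of the pyranone (C8a of the flavone), while the alkyne serves as a latent 1,3-diketone without a second acidic CH2.

**Step 11**
Reactants: 18 sulfinyl enaminone
Product: 20 2-(4-methoxyphenyl)-5-[(4-methylphenyl)sulfinyl]-4H-pyran-4-one (racemic at sulfur), via hydroxymethylene ynone 19 (not isolated)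
Conditions: AcOH–H2O (4:1), 60 °C
Reagents that add atoms: water, O
Why: Acid hydrolysis of the enaminone gives the chelated hydroxymethylene ketone 19, whose enol oxygen adds to the β-carbon of the ynone in a 6-endo-dig oxa-Michael cyclisation, the closure known from 4-pyranone and flavone syntheses from alkynyl 1,3-dicarbonyl compounds and o-hydroxyaryl ynones; any dimethylamine adduct of the ynone converges on 20 by addition–elimination.

**Step 12**
Reactants: 11 flavonyl bis(silyloxy)diene; 20 sulfinylpyranone
Product: 22 5,7-dihydroxy-4'-methoxy-8-(5,7,4'-tribenzyloxyflavon-8-yl)flavone, via cis-fused cycloadduct 21 (not isolated)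
Conditions: 11 (1.0 equiv), 20 (1.3 equiv), toluene, argon, rt → 80 °C; then 1 M HCl–THF, rt
Reagents that add atoms: none
Why: Proposed new method: diene 11 is a 4-aryl Chan-type diene whose largest HOMO coefficient lies on the aryl-bearing terminus, and it should add in a normal-electron-demand, strongly asynchronous (4+2) cycloaddition across C5=C6 of 20, bonding that terminus to the oxygen-bearing C6 (C8–C8a) and the ketene-acetal carbon to the sulfinyl-bearing C5 (C4a–C5), so that ring A closes as a six-membered carbocycle by intermolecular (4+2) annulation onto the finished ring C. Suprafacial addition leaves the sulfinyl group on C4a and the only available β-hydrogen, that on C8a, cis in 21, so thermal syn elimination of p-toluenesulfenic acid can only regenerate C4a=C8a; collapse of the C5 mixed ketal with loss of methanol and acid hydrolysis of the silyl ethers then give the aromatic 5,7-diol. The closest known reactions are the cycloaddition–elimination sequences of 2-sulfinylquinones, haloquinones and 3-acyl- or 3-sulfinylchromones with Danishefsky-, Brassard- and Chan-type dienes; a monocyclic 4-pyranone as dienophile together with a diene terminus that carries a di-ortho-substituted aryl group has not been shown. Regiochemistry is secured by matched polarisation, since C6 of 20 is β to both the ring ketone and the sulfinyl group and hence the electrophilic end, while site selectivity for C5=C6 over C2=C3 follows from the sulfinyl activation and from the anisyl group, which blocks and conjugatively stabilises C2=C3. The (1Z) geometry of 11 keeps the bulky flavonyl group on the outside of the s-cis diene, and both carbons that join in the leading bond carry a hydrogen, so the congested 8,8'' axis is laid down before ring A becomes planar. All four sp3 centres of 21 are erased and the sulfur centre leaves with the sulfenic acid, so no facial or endo/exo control is required, and the 8,8'' axis is obtained as the racemate.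

**Step 13**
Reactants: 22 tribenzyl biflavone
Product: 23 4'-O-methylcupressuflavone (CNP0322111.0)
Conditions: BCl3 (10 equiv, 1 M in CH2Cl2), C6HMe5 (10 equiv), CH2Cl2, −78 → −40 °C; then H2O
Reagents that add atoms: none
Why: Lewis-acid debenzylation of aryl benzyl ethers by BCl3 with pentamethylbenzene as a non-basic benzyl-cation scavenger suppresses C-benzylation of the phloroglucinol rings, and the 4'-methyl ether, which has no neighbouring carbonyl group for chelation, is not cleaved by BCl3 at low temperature.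

**Compound list**
1 | apigenin | O=c1cc(-c2ccc(O)cc2)oc2cc(O)cc(O)c12 | starting material
2 | 5,7-bis(benzyloxy)-2-[4-(benzyloxy)phenyl]-4H-chromen-4-one | O=c1cc(-c2ccc(OCc3ccccc3)cc2)oc2cc(OCc3ccccc3)cc(OCc3ccccc3)c12 | intermediate
3 | 5,7-bis(benzyloxy)-2-[4-(benzyloxy)phenyl]-8-iodo-4H-chromen-4-one | O=c1cc(-c2ccc(OCc3ccccc3)cc2)oc2c(I)c(OCc3ccccc3)cc(OCc3ccccc3)c12 | intermediate
4 | ethyl 2-{5,7-bis(benzyloxy)-2-[4-(benzyloxy)phenyl]-4-oxo-4H-chromen-8-yl}acetate | O=c1cc(-c2ccc(OCc3ccccc3)cc2)oc2c(CC(=O)OCC)c(OCc3ccccc3)cc(OCc3ccccc3)c12 | intermediate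
5 | 2-{5,7-bis(benzyloxy)-2-[4-(benzyloxy)phenyl]-4-oxo-4H-chromen-8-yl}acetic acid | O=c1cc(-c2ccc(OCc3ccccc3)cc2)oc2c(CC(=O)O)c(OCc3ccccc3)cc(OCc3ccccc3)c12 | intermediate
6 | Meldrum's acid (2,2-dimethyl-1,3-dioxane-4,6-dione) | CC1(C)OC(=O)CC(=O)O1 | starting material
7 | 5-[2-(5,7,4'-tribenzyloxyflavon-8-yl)-1-hydroxyethylidene]-2,2-dimethyl-1,3-dioxane-4,6-dione (not isolated) | O=c1cc(-c2ccc(OCc3ccccc3)cc2)oc2c(CC(O)=C3C(=O)OC(C)(C)OC3=O)c(OCc3ccccc3)cc(OCc3ccccc3)c12 | intermediate
8 | methyl 4-{5,7-bis(benzyloxy)-2-[4-(benzyloxy)phenyl]-4-oxo-4H-chromen-8-yl}-3-oxobutanoate | O=c1cc(-c2ccc(OCc3ccccc3)cc2)oc2c(CC(=O)CC(=O)OC)c(OCc3ccccc3)cc(OCc3ccccc3)c12 | intermediate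
9 | methyl (E)-4-(5,7,4'-tribenzyloxyflavon-8-yl)-3-(trimethylsilyloxy)but-2-enoate | O=c1cc(-c2ccc(OCc3ccccc3)cc2)oc2c(C/C(O[Si](C)(C)C)=C\C(=O)OC)c(OCc3ccccc3)cc(OCc3ccccc3)c12 | intermediate
10 | lithium (1E,3Z)-1-methoxy-4-(5,7,4'-tribenzyloxyflavon-8-yl)-3-(trimethylsilyloxy)buta-1,3-dien-1-olate (not isolated) | O=c1cc(-c2ccc(OCc3ccccc3)cc2)oc2c(/C=C(O[Si](C)(C)C)/C=C(/OC)[O-])c(OCc3ccccc3)cc(OCc3ccccc3)c12.[Li+] | intermediate
11 | 5,7-bis(benzyloxy)-2-[4-(benzyloxy)phenyl]-8-[(1Z,3Z)-4-methoxy-2,4-bis(trimethylsilyloxy)buta-1,3-dien-1-yl]-4H-chromen-4-one | O=c1cc(-c2ccc(OCc3ccccc3)cc2)oc2c(/C=C(O[Si](C)(C)C)/C=C(/OC)O[Si](C)(C)C)c(OCc3ccccc3)cc(OCc3ccccc3)c12 | intermediate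
12 | 4-ethynylanisole | COc1ccc(C#C)cc1 | starting material
13 | lithium (4-methoxyphenyl)acetylide (not isolated) | [Li]C#Cc1ccc(OC)cc1 | intermediate
14 | methyl 3-(4-methoxyphenyl)prop-2-ynoate | COC(=O)C#Cc1ccc(OC)cc1 | intermediate
15 | methyl p-tolyl sulfoxide (racemic) | CS(=O)c1ccc(C)cc1 | starting material
16 | lithiomethyl p-tolyl sulfoxide (not isolated) | [Li]CS(=O)c1ccc(C)cc1 | intermediate
17 | 4-(4-methoxyphenyl)-1-[(4-methylphenyl)sulfinyl]but-3-yn-2-one (racemic at sulfur) | COc1ccc(cc1)C#CC(=O)CS(=O)c1ccc(C)cc1 | intermediate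
18 | (1Z)-1-(dimethylamino)-5-(4-methoxyphenyl)-2-[(4-methylphenyl)sulfinyl]pent-1-en-4-yn-3-one (racemic at sulfur) | COc1ccc(cc1)C#CC(=O)/C(=C/N(C)C)S(=O)c1ccc(C)cc1 | intermediate
19 | (1E)-1-hydroxy-5-(4-methoxyphenyl)-2-[(4-methylphenyl)sulfinyl]pent-1-en-4-yn-3-one, chelated enol (not isolated) | COc1ccc(cc1)C#CC(=O)/C(=C\O)S(=O)c1ccc(C)cc1 | intermediate
20 | 2-(4-methoxyphenyl)-5-[(4-methylphenyl)sulfinyl]-4H-pyran-4-one (racemic at sulfur) | COc1ccc(cc1)-c1cc(=O)c(S(=O)c2ccc(C)cc2)co1 | intermediate
21 | cis-fused 5-methoxy-2-(4-methoxyphenyl)-4a-(p-tolylsulfinyl)-8-(5,7,4'-tribenzyloxyflavon-8-yl)-5,7-bis(trimethylsilyloxy)-4a,5,8,8a-tetrahydro-4H-chromen-4-one; racemic, sulfinyl on C4a and H on C8a cis, C5, C8 and S not assigned (not isolated) | COc1ccc(cc1)C1=CC(=O)[C@@]2(S(=O)c3ccc(C)cc3)[C@@H](O1)C(c1c(OCc3ccccc3)cc(OCc3ccccc3)c3c(=O)cc(-c4ccc(OCc5ccccc5)cc4)oc13)C(O[Si](C)(C)C)=CC2(OC)O[Si](C)(C)C | intermediate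
22 | 5,7-dihydroxy-4'-methoxy-8-(5,7,4'-tribenzyloxyflavon-8-yl)flavone (racemic axis) | COc1ccc(cc1)-c1cc(=O)c2c(O)cc(O)c(-c3c(OCc4ccccc4)cc(OCc4ccccc4)c4c(=O)cc(-c5ccc(OCc6ccccc6)cc5)oc34)c2o1 | intermediate
23 | 4'-O-methylcupressuflavone, CNP0322111.0 (racemic axis) | COc1ccc(-c2cc(=O)c3c(O)cc(O)c(-c4c(O)cc(O)c5c(=O)cc(-c6ccc(O)cc6)oc45)c3o2)cc1 | target

**Step count**
- Total step count: 13.
- Longest linear sequence: 9 steps (steps 1–7, 12, 13). The pyranone branch (steps 8–11) is made in parallel.

**Steps most likely to fail**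

1. **Step 12.**
   - Risks: the weakly aromatic pyranone may be too poor a dienophile for a diene with a hindered terminus. Conjugate addition may be followed by β-elimination of the ring oxygen, which opens ring C instead of closing ring A. The sulfenic acid released may protodesilylate unreacted diene.
   - Fallback (known cross-coupling chemistry): it sets out from iodide 3 and makes the biaryl bond directly. Purchased acacetin is benzylated (BnBr, K2CO3, DMF) to 5,7-bis(benzyloxy)-4'-methoxyflavone F1. This is iodinated as in step 2 to 5,7-bis(benzyloxy)-8-iodo-4'-methoxyflavone F2. Miyaura borylation (B2pin2, PdCl2(dppf), KOAc, dioxane, 90 °C) converts F2 into the 8-pinacolboronate of 5,7-bis(benzyloxy)-4'-methoxyflavone F3. Suzuki–Miyaura coupling of F3 with 3 (Pd(OAc)2, SPhos, K3PO4, toluene–water, 100 °C) should give 5,7,5'',7'',4'''-pentabenzyloxy-4'-methoxy-8,8''-biflavone F4. The conditions of step 13 bring F4 back to the route at 23.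

2. **Step 7.**
   - Risks: competing metalation of the flavone, C-silylation, formation of the inward (1E) isomer, and hydrolysis of the bis(trimethylsilyl) diene during handling.
   - Fallback: it sets out from β-keto ester 8 and introduces both silyl groups in one soft enolisation with TBSOTf and Et3N in CH2Cl2 at 0 °C, without any lithium amide. This should give 5,7-bis(benzyloxy)-2-[4-(benzyloxy)phenyl]-8-[(1Z,3Z)-2,4-bis(tert-butyldimethylsilyloxy)-4-methoxybuta-1,3-dien-1-yl]-4H-chromen-4-one F5, robust enough for filtration through deactivated silica. F5 takes the place of 11 in step 12, the work-up is changed to TBAF–AcOH in THF, and the route is rejoined at 22.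

3. **Step 9.**
   - Risks: conjugate addition of the sulfinyl carbanion to the ynoate, or attack on the ynone before it is deprotonated.
   - Fallback: it sets out from 12 and replaces acylation by addition and oxidation. Lithiation and formylation (n-BuLi, then DMF) give 3-(4-methoxyphenyl)prop-2-ynal F6. The anion of 15 adds to the aldehyde carbonyl at −78 °C to give 4-(4-methoxyphenyl)-1-[(4-methylphenyl)sulfinyl]but-3-yn-2-ol F7 as a diastereomer mixture. Oxidation of the propargylic alcohol with MnO2 in CH2Cl2, which leaves the sulfoxide alone, returns to the route at 17.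

**Further compounds**
F1 | step 12 | 5,7-bis(benzyloxy)-4'-methoxyflavone | COc1ccc(cc1)-c1cc(=O)c2c(OCc3ccccc3)cc(OCc3ccccc3)cc2o1
F2 | step 12 | 5,7-bis(benzyloxy)-8-iodo-4'-methoxyflavone | COc1ccc(cc1)-c1cc(=O)c2c(OCc3ccccc3)cc(OCc3ccccc3)c(I)c2o1
F3 | step 12 | 5,7-bis(benzyloxy)-4'-methoxy-8-(4,4,5,5-tetramethyl-1,3,2-dioxaborolan-2-yl)flavone | COc1ccc(cc1)-c1cc(=O)c2c(OCc3ccccc3)cc(OCc3ccccc3)c(B3OC(C)(C)C(C)(C)O3)c2o1
F4 | step 12 | 5,7,5'',7'',4'''-pentabenzyloxy-4'-methoxy-8,8''-biflavone (racemic axis) | COc1ccc(cc1)-c1cc(=O)c2c(OCc3ccccc3)cc(OCc3ccccc3)c(-c3c(OCc4ccccc4)cc(OCc4ccccc4)c4c(=O)cc(-c5ccc(OCc6ccccc6)cc5)oc34)c2o1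
F5 | step 7 | 5,7-bis(benzyloxy)-2-[4-(benzyloxy)phenyl]-8-[(1Z,3Z)-2,4-bis(tert-butyldimethylsilyloxy)-4-methoxybuta-1,3-dien-1-yl]-4H-chromen-4-one | O=c1cc(-c2ccc(OCc3ccccc3)cc2)oc2c(/C=C(O[Si](C)(C)C(C)(C)C)/C=C(/OC)O[Si](C)(C)C(C)(C)C)c(OCc3ccccc3)cc(OCc3ccccc3)c12
F6 | step 9 | 3-(4-methoxyphenyl)prop-2-ynal | COc1ccc(cc1)C#CC=O
F7 | step 9 | 4-(4-methoxyphenyl)-1-[(4-methylphenyl)sulfinyl]but-3-yn-2-ol (diastereomer mixture) | COc1ccc(cc1)C#CC(O)CS(=O)c1ccc(C)cc1
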